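**Retrosynthetic overview**

1. The 3,6-dihydro-1,2-dioxine ring (O1–O2–C3–C4=C5–C6) is cut at C5–C6 and at O2–C3 in one (3+3) operation. This gives a C6–O1–O2 unit (the hydroperoxy ketal of the side-chain ethyl ketone) and a C3–C4=C5 unit (an (S)-β-lactone that carries a (Z)-vinylsilane).
2. Enabling feature: the ring is a cyclic allylic peroxide in which C6 stands at the ketone (perketal) oxidation level, C5 is a vinylic CH, and C3 is both allylic and β to the carboxyl group. C6 can therefore be a peroxycarbenium electrophile, C5 the ipso-nucleophilic carbon of a vinylsilane, and C3 the β-carbon of a β-lactone that O2 opens with inversion, which also frees CH2CO2H.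
3. Hydroperoxy ketal: two Cu-catalysed asymmetric conjugate additions (butyl, then methyl) with an HWE olefination between them set both side-chain centres; methylenation and ozonolysis in methanol follow.
4. β-Lactone: propargyl alcohol, ethylmagnesiation/iodination, retro-Brook C-silylation, oxidation, catalytic asymmetric ketene–aldehyde cyclocondensation.
5. Ring order: the dioxine ring is the only ring of the target and is formed last, in the key step; the four-membered lactone is a temporary ring that is opened there.

Key step: step 11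

Remark on the chemistry: the facial sense of the three catalyst-controlled steps (1, 4 and 10) is assumed from the accepted models for these catalyst families; each ligand or alkaloid is available in both (pseudo)enantiomeric forms, so the antipode would be used if the first run showed the opposite sense.

**Route**

Step 1
Reactants: 1 methyl (E)-pent-2-enoate
Product: 2 methyl (S)-3-ethylheptanoate
Conditions: n-BuMgBr, CuI (2 mol%), (R)-Tol-BINAP (3 mol%), t-BuOMe, −40 °C; MeOH, aq. NH4Cl
Reagents that add atoms: n-butylmagnesium bromide CCCC[Mg]Br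
Why: Cu-catalysed asymmetric conjugate addition of a Grignard reagent to an (E)-enoate, in which the chiral copper–bisphosphine complex selects the β-face and should set the ethyl/butyl carbon as S.

Step 2
Reactants: 2 methyl (S)-3-ethylheptanoate
Product: 3 (S)-3-ethylheptanal
Conditions: i-Bu2AlH (1.05 equiv), CH2Cl2, −78 °C; MeOH, aq. potassium sodium tartrate
Reagents that add atoms: none
Why: Partial reduction of a methyl ester stops at the aluminium hemiacetal at −78 °C and gives the aldehyde on work-up; the stereocentre is β to the carbonyl and cannot epimerise.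

Step 3
Reactants: 3 (S)-3-ethylheptanal; 4 diethyl (2-oxobutyl)phosphonate
Product: 5 (S,E)-7-ethylundec-4-en-3-one
Conditions: LiCl, i-Pr2NEt, MeCN, rt
Reagents that add atoms: none
Why: Horner–Wadsworth–Emmons olefination under Masamune–Roush conditions should give the (E)-enone with a base too weak to cause aldol side reactions of the aldehyde.

Step 4
Reactants: 5 (S,E)-7-ethylundec-4-en-3-one
Product: 6 (5S,7S)-7-ethyl-5-methylundecan-3-one
Conditions: MeMgBr, CuBr·SMe2 (5 mol%), (S)-1-[(R)-2-(diphenylphosphino)ferrocenyl]ethyldicyclohexylphosphine (6 mol%), t-BuOMe, −75 °C; aq. NH4Cl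
Reagents that add atoms: methylmagnesium bromide C[Mg]Br
Why: Cu-catalysed asymmetric conjugate addition of MeMgBr to an acyclic enone, in which the ferrocenyl diphosphine–copper complex controls the β-face and should set C5 as S irrespective of the remote C7 centre.

Step 5
Reactants: 6 (5S,7S)-7-ethyl-5-methylundecan-3-one
Product: 7 (4S,6S)-2,6-diethyl-4-methyldec-1-ene
Conditions: Ph3PCH3Br, KOt-Bu, THF, 0 °C → rt
Reagents that add atoms: methylenetriphenylphosphorane C=P(c1ccccc1)(c1ccccc1)c1ccccc1
Why: Wittig methylenation of an unhindered ketone; no stereocentre is α to the carbonyl, so nothing can epimerise.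

Step 6
Reactants: 7 (4S,6S)-2,6-diethyl-4-methyldec-1-ene
Product: 9 (5S,7S)-7-ethyl-3-hydroperoxy-3-methoxy-5-methylundecane (both epimers at C3), via carbonyl oxide 8 (not isolated)
Conditions: O3, CH2Cl2/MeOH 4:1, −78 °C; N2 purge; concentration below 20 °C without reductive work-up
Reagents that add atoms: ozone [O-][O+]=O; methanol CO
Why: Ozonolysis of a 1,1-disubstituted alkene in methanol: cycloreversion of the primary ozonide gives formaldehyde and the more substituted carbonyl oxide 8, which methanol traps as the α-methoxy hydroperoxide; the new perketal carbon forms as both epimers, which is harmless because it becomes planar in step 11.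

Step 7
Reactants: 10 prop-2-yn-1-ol
Product: 12 (Z)-2-ethyl-3-iodoprop-2-en-1-ol, via magnesium chelate 11 (not isolated)
Conditions: EtMgBr (2.5 equiv), CuI (10 mol%), THF, −10 °C → rt; then I2, −40 → 0 °C; aq. NH4Cl
Reagents that add atoms: ethylmagnesium bromide CC[Mg]Br; iodine II
Why: Cu-catalysed anti-carbomagnesiation of propargyl alcohol places ethyl on C2 and magnesium on C3 within a five-membered alkoxide chelate, and iodinolysis of the C–Mg bond with retention should give the iodide with iodine cis to CH2OH.

Step 8
Reactants: 12 (Z)-2-ethyl-3-iodoprop-2-en-1-ol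
Product: 15 (Z)-2-ethyl-3-(trimethylsilyl)prop-2-en-1-ol, via silyl ether 13 (not isolated), via vinyllithium 14 (not isolated)
Conditions: n-BuLi (1.0 equiv), THF, −78 °C, then Me3SiCl, −78 → 0 °C; t-BuLi (2.1 equiv), −78 → −30 °C; aq. NH4Cl
Reagents that add atoms: chlorotrimethylsilane C[Si](C)(C)Cl
Why: O-silylation, iodine–lithium exchange with retention and retro-[1,4]-Brook migration of silicon from oxygen to carbon, which is possible only because lithium and CH2OSi are cis, should give the C-silyl alcohol with silicon cis to CH2OH.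

Step 9
Reactants: 15 (Z)-2-ethyl-3-(trimethylsilyl)prop-2-en-1-ol
Product: 16 (Z)-2-ethyl-3-(trimethylsilyl)prop-2-enal
Conditions: activated MnO2, CH2Cl2, rt, dark
Reagents that add atoms: none
Why: Allylic oxidation with MnO2 under neutral conditions should leave the geometry of the vinylsilane untouched.

Step 10
Reactants: 16 (Z)-2-ethyl-3-(trimethylsilyl)prop-2-enal
Product: 17 (S)-4-[(Z)-1-(trimethylsilyl)but-1-en-2-yl]oxetan-2-one
Conditions: CH3COCl (slow addition), i-Pr2NEt, O-trimethylsilylquinidine (10 mol%), LiClO4, CH2Cl2/Et2O, −78 °C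
Reagents that add atoms: acetyl chloride CC(=O)Cl
Why: Cinchona alkaloid/LiClO4-catalysed acyl halide–aldehyde cyclocondensation (formal ketene–aldehyde (2+2)): the chiral ammonium enolate adds to the lithium-activated aldehyde and lactonises, which should set the lactone carbon as S.

Step 11
Reactants: 9 (5S,7S)-7-ethyl-3-hydroperoxy-3-methoxy-5-methylundecane; 17 (S)-4-[(Z)-1-(trimethylsilyl)but-1-en-2-yl]oxetan-2-one
Product: 20 2-[(3R,6R)-4,6-diethyl-6-[(2S,4S)-4-ethyl-2-methyloctyl]-3,6-dihydro-1,2-dioxin-3-yl]acetic acid, via seco peroxyketal acid 18 (not isolated), via peroxycarbenium ion 19 (not isolated)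
Conditions: 9 (1.2 equiv), Sc(OTf)3 (5 mol%), 4 Å molecular sieves, CH2Cl2, −40 °C; then 2,6-di-tert-butyl-4-methylpyridine, SnCl4 (1.1 equiv), −78 → −40 °C; aq. pH 7 phosphate buffer
Reagents that add atoms: none
Why: Proposed new method: Sc(OTf)3 activates the strained allylic lactone 17 so that the hydroperoxy oxygen of 9 opens it at the alkyl C–O bond with inversion (O2–C3 bond, free CO2H, intermediate 18); SnCl4 then ionises the methoxy group of the perketal to the peroxycarbenium ion 19, which is attacked by the silicon-bearing carbon of the (Z)-vinylsilane (C5–C6 bond), and the β-silyl cation loses Me3Si+ to leave the C4=C5 double bond. The closest known reactions are the Lewis-acid opening of oxetanes by hydroperoxides, the additions and cyclisations of perketal-derived peroxycarbenium ions onto allylsilanes and alkenes, and vinylsilane-terminated oxocarbenium (silyl-Prins) cyclisations; their combination as a (3+3) annulation on a β-lactone is new. The single ring closes in a 6-endo mode with respect to the vinylsilane through a half-chair transition state. C3 is fixed by SN2 inversion of the (S)-lactone carbon, and both epimers of the perketal carbon of 9 converge on the planar ion 19, whose face is chosen in the ring closure: silicon must leave anti to the incoming C6, which should place CH2CO2H at C3 pseudo-equatorial, and the larger branched chain of 19 should take the position anti to the O–O bond, so that the ethyl group at C6 ends up cis to CH2CO2H (6R). The step needs alkyl–oxygen instead of acyl–oxygen cleavage of the lactone (secured by the allylic, strained C–O bond under acid), ionisation of OMe instead of the peroxide (tin Lewis acid on a dialkyl perketal) and clean ipso substitution (β-silicon effect and Z geometry of 17).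

**Compound list**

1 | methyl (E)-pent-2-enoate | CC/C=C/C(=O)OC | starting material
2 | methyl (S)-3-ethylheptanoate | CCCC[C@H](CC)CC(=O)OC | intermediate
3 | (S)-3-ethylheptanal | CCCC[C@H](CC)CC=O | intermediate
4 | diethyl (2-oxobutyl)phosphonate | CCC(=O)CP(=O)(OCC)OCC | starting material
5 | (S,E)-7-ethylundec-4-en-3-one | CCCC[C@H](CC)C/C=C/C(=O)CC | intermediate
6 | (5S,7S)-7-ethyl-5-methylundecan-3-one | CCCC[C@H](CC)C[C@H](C)CC(=O)CC | intermediate
7 | (4S,6S)-2,6-diethyl-4-methyldec-1-ene | CCCC[C@H](CC)C[C@H](C)CC(=C)CC | intermediate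
8 | carbonyl oxide of ketone 6 (not isolated) | CCCC[C@H](CC)C[C@H](C)CC(CC)=[O+][O-] | intermediate
9 | (5S,7S)-7-ethyl-3-hydroperoxy-3-methoxy-5-methylundecane (both epimers at C3) | CCCC[C@H](CC)C[C@H](C)CC(CC)(OC)OO | intermediate
10 | prop-2-yn-1-ol | OCC#C | starting material
11 | 4-ethyl-2,5-dihydro-1,2-oxamagnesole, the cyclic vinylmagnesium alkoxide (not isolated) | CCC1=C[Mg]OC1 | intermediate
12 | (Z)-2-ethyl-3-iodoprop-2-en-1-ol | OC/C(CC)=C\I | intermediate
13 | (Z)-[(2-ethyl-3-iodoprop-2-en-1-yl)oxy]trimethylsilane (not isolated) | C[Si](C)(C)OC/C(CC)=C\I | intermediate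
14 | (Z)-[2-ethyl-3-(trimethylsilyloxy)prop-1-en-1-yl]lithium (not isolated) | C[Si](C)(C)OC/C(CC)=C\[Li] | intermediate
15 | (Z)-2-ethyl-3-(trimethylsilyl)prop-2-en-1-ol | OC/C(CC)=C\[Si](C)(C)C | intermediate
16 | (Z)-2-ethyl-3-(trimethylsilyl)prop-2-enal | O=C/C(CC)=C\[Si](C)(C)C | intermediate
17 | (S)-4-[(Z)-1-(trimethylsilyl)but-1-en-2-yl]oxetan-2-one | C[Si](C)(C)/C=C(CC)\[C@@H]1CC(=O)O1 | intermediate
18 | (3R,4Z)-4-ethyl-3-{[(5S,7S)-7-ethyl-3-methoxy-5-methylundecan-3-yl]peroxy}-5-(trimethylsilyl)pent-4-enoic acid (not isolated) | CCCC[C@H](CC)C[C@H](C)CC(CC)(OC)OO[C@H](CC(=O)O)/C(CC)=C\[Si](C)(C)C | intermediate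
19 | peroxycarbenium ion formed from 18 by loss of methoxide (not isolated) | CCCC[C@H](CC)C[C@H](C)CC(CC)=[O+]O[C@H](CC(=O)O)/C(CC)=C\[Si](C)(C)C | intermediate
20 | 2-[(3R,6R)-4,6-diethyl-6-[(2S,4S)-4-ethyl-2-methyloctyl]-3,6-dihydro-1,2-dioxin-3-yl]acetic acid | CCCC[C@H](CC)C[C@H](C)C[C@]1(CC)C=C(CC)[C@@H](CC(=O)O)OO1 | target

**Step count and risks**

Total step count: 11. Longest linear sequence: 7 steps (steps 1–6 and 11); the lactone branch is 5 steps (steps 7–11).

Steps most likely to fail:

1. Step 11 (proposed new method). Three processes may go wrong: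
   - The hydroperoxy ketal may ionise and add to the vinylsilane before the lactone is opened; C6 would then form without ring control, or the β-silyl cation would be captured by the free peroxide or the carboxyl group.
   - The lactone may ionise to an allyl cation, with loss of configurational integrity at C3 or decarboxylation.
   - Face selection at C6 between ethyl and the branched chain may be poor.

   The fallback uses known chemistry, sets out from 12 and 6 and comes back at 20, and gives up the stereocontrol of the key step, so the ring isomers must be separated. Oxidation of 12 with MnO2 should give (Z)-2-ethyl-3-iodoprop-2-enal F1, and a Wittig reaction with Ph3P=CHCO2Me should give methyl (2E,4Z)-4-ethyl-5-iodopenta-2,4-dienoate F2. Iodine–magnesium exchange (i-PrMgCl·LiCl, THF, −78 °C) and addition to ketone 6 in the presence of LaCl3·2LiCl should give the tertiary allylic alcohol methyl (2E,4Z,8S,10S)-4,6,10-triethyl-6-hydroxy-8-methyltetradeca-2,4-dienoate F3 as both C6 epimers. Acid-catalysed exchange with H2O2 (ethereal H2O2, cat. H2SO4, 0 °C) should give the tertiary hydroperoxide methyl (2E,4Z,8S,10S)-4,6,10-triethyl-6-hydroperoxy-8-methyltetradeca-2,4-dienoate F4. Intramolecular oxa-Michael addition (Et2NH, CF3CH2OH) should close the ring to methyl 2-[(3R,6R)-4,6-diethyl-6-[(2S,4S)-4-ethyl-2-methyloctyl]-3,6-dihydro-1,2-dioxin-3-yl]acetate F5, which is separated from its ring diastereomers by chromatography. Hydrolysis (LiOH, THF/H2O, 0 °C, then mild acid) gives 20.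

2. Step 10. The cycloaddition may be slow with the hindered, conjugated aldehyde, the enal may isomerise from Z to E through reversible conjugate addition of the amine catalyst, and the enantioselectivity may be eroded. The fallback sets out from 16 and comes back at 17. Aldol addition of doubly lithiated (S)-2-hydroxy-1,2,2-triphenylethyl acetate (LiN(i-Pr)2, THF, −78 °C, MgBr2) to 16 should give (S)-2-hydroxy-1,2,2-triphenylethyl (S,Z)-4-ethyl-3-hydroxy-5-(trimethylsilyl)pent-4-enoate F6. Saponification (KOH, MeOH/H2O) should give (S,Z)-4-ethyl-3-hydroxy-5-(trimethylsilyl)pent-4-enoic acid F7 and return the triphenylglycol. Carboxyl activation (PhSO2Cl, pyridine, 0 °C) closes the lactone with retention at the carbinol carbon to give 17.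

3. Step 4. Catalyst control may be incomplete (lower diastereomeric purity of the 1,3-related centres, which cannot be corrected by separation of hydrocarbons later), and 1,2-addition may compete. The fallback replaces catalyst control by auxiliary control, sets out from 3 and comes back at 6. HWE olefination of 3 with diethyl {2-oxo-2-[(R)-2-oxo-4-phenyloxazolidin-3-yl]ethyl}phosphonate (LiCl, i-Pr2NEt, MeCN) should give (R)-3-[(S,E)-5-ethylnon-2-enoyl]-4-phenyloxazolidin-2-one F8. Addition of MeMgBr/CuBr·SMe2 (THF/Me2S, −30 °C) anti to phenyl in the chelated s-cis imide should give (R)-3-[(3S,5S)-5-ethyl-3-methylnonanoyl]-4-phenyloxazolidin-2-one F9, a crystalline imide that can be purified. MeONHMe·HCl/AlMe3 should give (3S,5S)-5-ethyl-N-methoxy-N,3-dimethylnonanamide F10, and EtMgBr (THF, 0 °C) gives 6.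

**Further compounds**

F1 | step 11 | (Z)-2-ethyl-3-iodoprop-2-enal | O=C/C(CC)=C\I
F2 | step 11 | methyl (2E,4Z)-4-ethyl-5-iodopenta-2,4-dienoate | COC(=O)/C=C/C(CC)=C\I
F3 | step 11 | methyl (2E,4Z,8S,10S)-4,6,10-triethyl-6-hydroxy-8-methyltetradeca-2,4-dienoate (both C6 epimers) | CCCC[C@H](CC)C[C@H](C)CC(O)(CC)/C=C(CC)\C=C\C(=O)OC
F4 | step 11 | methyl (2E,4Z,8S,10S)-4,6,10-triethyl-6-hydroperoxy-8-methyltetradeca-2,4-dienoate (both C6 epimers) | CCCC[C@H](CC)C[C@H](C)CC(OO)(CC)/C=C(CC)\C=C\C(=O)OC
F5 | step 11 | methyl 2-[(3R,6R)-4,6-diethyl-6-[(2S,4S)-4-ethyl-2-methyloctyl]-3,6-dihydro-1,2-dioxin-3-yl]acetate | CCCC[C@H](CC)C[C@H](C)C[C@]1(CC)C=C(CC)[C@@H](CC(=O)OC)OO1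
F6 | step 10 | (S)-2-hydroxy-1,2,2-triphenylethyl (S,Z)-4-ethyl-3-hydroxy-5-(trimethylsilyl)pent-4-enoate | C[Si](C)(C)/C=C(CC)\[C@@H](O)CC(=O)O[C@@H](c1ccccc1)C(O)(c1ccccc1)c1ccccc1
F7 | step 10 | (S,Z)-4-ethyl-3-hydroxy-5-(trimethylsilyl)pent-4-enoic acid | C[Si](C)(C)/C=C(CC)\[C@@H](O)CC(=O)O
F8 | step 4 | (R)-3-[(S,E)-5-ethylnon-2-enoyl]-4-phenyloxazolidin-2-one | CCCC[C@H](CC)C/C=C/C(=O)N1[C@H](c2ccccc2)COC1=O
F9 | step 4 | (R)-3-[(3S,5S)-5-ethyl-3-methylnonanoyl]-4-phenyloxazolidin-2-one | CCCC[C@H](CC)C[C@H](C)CC(=O)N1[C@H](c2ccccc2)COC1=O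
F10 | step 4 | (3S,5S)-5-ethyl-N-methoxy-N,3-dimethylnonanamide | CCCC[C@H](CC)C[C@H](C)CC(=O)N(C)OC
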